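## The problem

The target **14** is a depside. Ring A is olivetolic acid (2,4-dihydroxy-6-pentylbenzoic acid) and ring B is 3-chloro-2-hydroxy-4-methoxy-6-propylbenzoic acid. The only link between them is the aryl ester from the ring B carboxyl carbon to O4 of ring A. There is no stereocentre, so every difficulty is one of regiochemistry and functional-group tolerance.

Ring B carries five different substituents, with chlorine at C3' wedged between the C2' hydroxyl and the C4' methoxy group. Chlorinating a 2-hydroxy-4-methoxy-6-propylbenzoate would have to choose between C3' and C5', both activated by oxygen, so the halogen is better built in than added. The ester must be formed at O4 of ring A in the presence of O2 and the ring A carboxyl, and the acylating carbon of ring B is flanked by a hydroxyl and a propyl group.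

Three groups will not survive rough treatment. The depside ester is cleaved by hydroxide, alkoxide and amines. The two electron-rich salicylic acids lose CO2 when heated or held in acid, ring A most readily. The aryl chloride is at risk under reducing conditions.

What opens the structure up is that ring B is a folded tetraketide. The carboxyl on C1', the oxygens on C2' and C4' and the alkyl chain on C6' alternate, and C3' lies between two oxygen-bearing carbons, exactly like C4 of an acetoacetate. A 4-chloroacetoacetate therefore maps onto the ester carbon, C1', C2' and C3' with chlorine in place, and a butanoyl ketene acetal maps onto C4', C5', C6' and the propyl chain.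

## Retrosynthesis

**14 from 13.** The first cut is the benzyl–oxygen bond of a ring A benzyl ester. The ring A carboxyl has to be masked while ring B is attached, and it must be unmasked without hydrolysis because the depside link would not survive. A benzyl ester removed by hydrogenolysis meets both needs; esters that need acid or base for removal would endanger the depside ester or invite decarboxylation. The forward step must cleave the benzyl group and leave the C3'–Cl bond alone.

**13 from 9 and 11.** The depside C(=O)–O4 bond is cut next. It is the only bond joining the halves, and it divides the molecule into two arenes of similar size, the ring B acid **9** and the ring A phenol **11**. Cutting inside ring B with the aryl ester already present would carry that labile ester through Lewis-acid ring construction. The forward reaction has to acylate O4 only, with a carboxyl that is hindered on both sides. Mixed-anhydride activation should do this without masking O2', because the O2 hydroxyls of both partners are hydrogen-bonded to their neighbouring carbonyl groups.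

**11 from 10.** Cutting the benzyl–oxygen bond of **11** leads to olivetolic acid **10**, which already holds all of ring A. Only selective alkylation of the carboxylate beside two phenols is required.

**9 from 8.** The acid **9** is traced to its ethyl ester **8**, the form in which the ring synthesis delivers the C1' carboxyl. The forward step is the saponification of a di-ortho-substituted salicylate and must avoid decarboxylation.

**8 from 3 and 6.** Ring B is cut at C3'–C4' and C1'–C6'. This pair of cuts gives each fragment three ring carbons with its natural polarity. Diene **3** is a 1,3-dinucleophile (terminal carbon becomes C3', central carbon C1'). Enone **6** is a 1,3-dielectrophile (acetal carbon becomes C4', ketone carbon C6'). Other pairs of ring bonds would need an alkyne partner or a later oxidation, and none would bring the chlorine in with a purchasable reagent. The precursors hold four and six skeletal carbons, and all five substituents arrive in place. The forward reaction must make its first bond between the chlorinated diene terminus and the acetal carbon.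

**3 from 2 from 1.** Diene **3** is reached by removing its two O–Si bonds in turn, through silyl enol ether **2**, back to ethyl 4-chloro-3-oxobutanoate **1**. Nothing is asked beyond two O-silylations that leave the chloromethyl group intact.

**6 from 4 and 5.** Enone **6** is cut at the bond between its carbonyl carbon and the vinyl carbon, giving butanoyl chloride **4** and 1,1-dimethoxyethene **5**. The forward step is a C-acylation of the ketene acetal that must stop at the push–pull alkene.

## Roads not taken

**Alternative 1:** The cut falls in ring A, which would be built as a cyclohexanedione, acylated, and aromatized late. In the forward key step the sodium enolate of dibenzyl malonate A1 adds to (E)-non-3-en-2-one A2 (Michael addition, C1–C6). The methyl ketone then condenses onto a malonate ester carbonyl (Claisen closure, C2–C3) to give benzyl 2,4-dioxo-6-pentylcyclohexane-1-carboxylate A3.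

- Merits: the building blocks are cheap, the benzyl ester is in place from the start, and the decarboxylation-prone resorcylic acid never appears free.
- Weak points: the effort goes into the ring that can be bought as **10**, while ring B, where the chlorine problem lies, still has to be made. O-acylation of A3 with **9** would give an enol ester, which is itself an acyl donor and prone to O-to-C acyl migration. The two enol oxygens of A3 must also be told apart. The final dehydrogenation, with a halogen or quinone oxidant, would run in the presence of an electron-rich ring B with a free C5' position.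
- Comparison: if supply of **10** were the bottleneck, this construction of ring A would be the better one, and it could feed **11** into the chosen plan after aromatization. The chosen plan sets against it that it solves the ring B substitution pattern, which this road leaves open.

**Alternative 2:** Both bonds at the ester carbonyl are cut (C1'–C=O and C=O–O4). The forward key step joins the aryl iodide 3-(benzyloxy)-2-chloro-4-iodo-1-methoxy-5-propylbenzene A4, carbon monoxide A5 and the O4 hydroxyl of **11** on a palladium catalyst carrying a wide-bite-angle diphosphine. The product is benzyl 4-{[2-(benzyloxy)-3-chloro-4-methoxy-6-propylbenzoyl]oxy}-2-hydroxy-6-pentylbenzoate A6.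

- Merits: it is as convergent as the chosen esterification, and it avoids both the saponification of a hindered ester and the free ring B acid. In that respect it is better.
- Weak points: A4 must itself be made by two electrophilic halogenations of a resorcinol ether, each with two activated positions open, so the regiochemical problem is doubled. The acylpalladium intermediate is flanked by benzyloxy and propyl groups and must be captured by a weakly nucleophilic phenoxide. No ring is formed, and a benzyl ether is added that must come off later.
- Comparison: the chosen plan sets against the cleaner ester formation a ring synthesis in which every substituent position follows from connectivity, and it needs no carbonylation of a hindered halide.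

**Alternative 3:** Ring B is cut at C1'–C2' and C5'–C6' and grown on ring A. The forward key step is a Diels–Alder reaction between the ring A aryl alkynoate benzyl 4-(hex-2-ynoyloxy)-2-hydroxy-6-pentylbenzoate A7 and 2-chloro-1,3-dimethoxy-1-(trimethylsilyloxy)buta-1,3-diene A8. Expulsion of one methoxy and one silyl group from the acetal carbon aromatizes the adduct to benzyl 4-[(3-chloro-2-hydroxy-4-methoxy-6-propylbenzoyl)oxy]-2-hydroxy-6-pentylbenzoate A9, which is the same compound as **13**.

- Merits: it is the shortest endgame. The depside ester exists before ring B does, so neither a hindered saponification nor a hindered esterification is needed, and only hydrogenolysis follows. The normal polarity of diene and ynoate gives the right regiochemistry.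
- Weak points: a β-alkyl alkynoate is a sluggish dienophile that needs heat. The chlorine on the central diene carbon lowers its reactivity further. The ketene acetal diene can instead attack the activated aryl ester or be desilylated by the free O2 phenol of ring A.
- Comparison: if the cycloaddition worked, this road would be shorter and more convergent than the chosen one. The chosen plan sets against it a ring closure that runs at low temperature on two small fragments, each step of which (conjugate addition, aldol closure) is driven by a strongly polarized acceptor, with the sensitive ester introduced only afterwards.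

Key step: step 4

Assumption: the double-bond geometries written for **2**, **3** and **7** are chosen for definiteness. All of these sp2 carbons end up in the arene, so the geometry has no bearing on the outcome. Compounds **1**, **4**, **5** and **10** are taken as purchasable.

Step 1
Reactants: 1 ethyl 4-chloro-3-oxobutanoate
Product: 2 ethyl (2Z)-4-chloro-3-(trimethylsilyloxy)but-2-enoate
Conditions: TMSCl, Et3N, toluene, 20 °C
Reagents that add atoms: chlorotrimethylsilane, C[Si](C)(C)Cl
Why: Silyl enol ether formation: the strongly enolized β-keto ester is silylated on oxygen by TMSCl/Et3N, and at room temperature in a non-polar solvent the chloromethyl group should not be alkylated by the amine.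

Step 2
Reactants: 2 ethyl (2Z)-4-chloro-3-(trimethylsilyloxy)but-2-enoate
Product: 3 (1Z,3Z)-4-chloro-1-ethoxy-1,3-bis(trimethylsilyloxy)buta-1,3-diene
Conditions: LiN(iPr)2, THF, −78 °C; then TMSCl, −78 → 20 °C
Reagents that add atoms: chlorotrimethylsilane, C[Si](C)(C)Cl
Why: γ-Deprotonation of the vinylogous ester at the CH2Cl group gives the extended dienolate, which TMSCl traps on the ester oxygen; this is the standard second silylation leading to 1,3-bis(silyloxy)buta-1,3-dienes, and −78 °C keeps the α-chloro carbanion from alkylating itself.

Step 3
Reactants: 4 butanoyl chloride, 5 1,1-dimethoxyethene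
Product: 6 1,1-dimethoxyhex-1-en-3-one
Conditions: 5 (2.2 equiv), Et2O, 0 → 20 °C
Reagents that add atoms: none
Why: C-Acylation of a ketene acetal: the electron-rich CH2 carbon of 5 attacks the acid chloride and the dimethoxycarbenium ion loses a proton to give the push–pull alkene 6. The second equivalent of 5 takes up the HCl, so no amine base is present that could turn 4 into ethylketene.

Step 4
Reactants: 3 (1Z,3Z)-4-chloro-1-ethoxy-1,3-bis(trimethylsilyloxy)buta-1,3-diene, 6 1,1-dimethoxyhex-1-en-3-one
Product: 8 ethyl 3-chloro-2-hydroxy-4-methoxy-6-propylbenzoate, via open-chain chloro enone adduct 7 (not isolated)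
Conditions: TiCl4 (1.1 equiv), CH2Cl2, −78 → 20 °C; then aq. HCl
Reagents that add atoms: none
Why: TiCl4 binds the carbonyl oxygen of 6, so that C1 becomes a dimethoxycarbenium-like centre and C3 a titanium enolate carbon; the chlorine-bearing terminus of 3, its vinylogous and most nucleophilic carbon, adds to C1 in a Mukaiyama–Michael step (C3'–C4'), and loss of one methoxy group restores the enone as the vinylogous ester 7. The silyl ketene acetal carbon that remains (the future C1') then attacks the TiCl4-activated propyl ketone in a Mukaiyama-type aldol closure, 6-(enolexo)-exo-trig, which forms C1'–C6' and the six-membered ring B. Elimination of the tertiary titanium alkoxide and enolization of the C2' ketone give the arene, which makes the sequence irreversible. The closest known reaction type is the TiCl4-mediated formal (3+3) cyclocondensation of 1,3-bis(silyloxy)buta-1,3-dienes, 4-chloro dienes among them, with 3-alkoxy and 3-silyloxy enones and with 1,1-dimethoxy-1-en-3-ones to give salicylates. No stereocentre is formed: the C4 centre and the double-bond geometry of 7 vanish on aromatization, and the push–pull double bond of 7 can rotate under the Lewis acid into the geometry that closes. The selectivity needed is that the diene terminus bonds to the acetal carbon and the central carbon to the ketone carbon; the reverse order would exchange methoxy and propyl on the ring. It is secured by the polarization of 6, a vinylogous carbonate whose carbonyl carbon is a poor electrophile until the methoxy group has left, and by the order of nucleophilicity in 3 (terminal before central carbon). Chlorine, hydroxyl, methoxy, ester and propyl are thus all placed by the connectivity of the two fragments.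

Step 5
Reactants: 8 ethyl 3-chloro-2-hydroxy-4-methoxy-6-propylbenzoate
Product: 9 3-chloro-2-hydroxy-4-methoxy-6-propylbenzoic acid
Conditions: KOH, DMSO–H2O, 90 °C; then cold aq. HCl
Reagents that add atoms: potassium hydroxide, [K+].[OH-]
Why: Saponification of a di-ortho-substituted salicylate needs poorly solvated hydroxide, hence KOH in aqueous DMSO. The aryl chloride and methyl ether on the phenoxide ring are inert to hydroxide, and acidification in the cold should avoid decarboxylation.

Step 6
Reactants: 10 olivetolic acid
Product: 11 benzyl 2,4-dihydroxy-6-pentylbenzoate
Conditions: BnBr, KHCO3, DMF, 20 °C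
Reagents that add atoms: benzyl bromide, BrCc1ccccc1
Why: Carboxylate O-alkylation (SN2): KHCO3 deprotonates only the carboxylic acid, so benzyl bromide should give the ester and leave both phenols free; room temperature avoids decarboxylation of 10.

Step 7
Reactants: 9 3-chloro-2-hydroxy-4-methoxy-6-propylbenzoic acid, 11 benzyl 2,4-dihydroxy-6-pentylbenzoate
Product: 13 benzyl 4-[(3-chloro-2-hydroxy-4-methoxy-6-propylbenzoyl)oxy]-2-hydroxy-6-pentylbenzoate, via mixed trifluoroacetic anhydride 12 (not isolated)
Conditions: (CF3CO)2O, toluene, 20 °C; aq. NaHCO3 work-up
Reagents that add atoms: none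
Why: Trifluoroacetic anhydride-mediated esterification, the standard way of joining depside halves: mixed anhydride 12 of the electron-rich, 2,6-disubstituted acid ionizes towards the acylium ion and acylates the free O4 phenol of 11. The O2 hydroxyls of both partners are hydrogen-bonded to their neighbouring carbonyl groups (that of 9 is also flanked by chlorine) and should stay unacylated, and any aryl trifluoroacetate is cleaved on bicarbonate work-up.

Step 8
Reactants: 13 benzyl 4-[(3-chloro-2-hydroxy-4-methoxy-6-propylbenzoyl)oxy]-2-hydroxy-6-pentylbenzoate
Product: 14 4-[(3-chloro-2-hydroxy-4-methoxy-6-propylbenzoyl)oxy]-2-hydroxy-6-pentylbenzoic acid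
Conditions: H2 (1 atm), Pd/C (10% Pd), EtOAc, 20 °C
Reagents that add atoms: none
Why: Hydrogenolysis of a benzyl ester over Pd/C is fast and neutral, so the depside ester is not touched. An aryl chloride on an electron-rich ring is reduced far more slowly, especially without base, and the reaction is stopped after uptake of one equivalent of H2.

## Compound list

1 | ethyl 4-chloro-3-oxobutanoate | CCOC(=O)CC(=O)CCl | starting material
2 | ethyl (2Z)-4-chloro-3-(trimethylsilyloxy)but-2-enoate | CCOC(=O)/C=C(\O[Si](C)(C)C)CCl | intermediate
3 | (1Z,3Z)-4-chloro-1-ethoxy-1,3-bis(trimethylsilyloxy)buta-1,3-diene | Cl/C=C(\O[Si](C)(C)C)/C=C(/OCC)O[Si](C)(C)C | intermediate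
4 | butanoyl chloride | CCCC(Cl)=O | starting material
5 | 1,1-dimethoxyethene | C=C(OC)OC | starting material
6 | 1,1-dimethoxyhex-1-en-3-one | CCCC(=O)C=C(OC)OC | intermediate
7 | ethyl (5E)-4-chloro-5-methoxy-3,7-dioxodec-5-enoate (racemic at C4; present as its titanium or silyl enolate, drawn in the keto form; not isolated) | CCOC(=O)CC(=O)C(Cl)/C(OC)=C\C(=O)CCC | intermediate
8 | ethyl 3-chloro-2-hydroxy-4-methoxy-6-propylbenzoate | CCCc1cc(OC)c(Cl)c(O)c1C(=O)OCC | intermediate
9 | 3-chloro-2-hydroxy-4-methoxy-6-propylbenzoic acid | CCCc1cc(OC)c(Cl)c(O)c1C(=O)O | intermediate
10 | olivetolic acid (2,4-dihydroxy-6-pentylbenzoic acid) | CCCCCc1cc(O)cc(O)c1C(=O)O | starting material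
11 | benzyl 2,4-dihydroxy-6-pentylbenzoate | CCCCCc1cc(O)cc(O)c1C(=O)OCc1ccccc1 | intermediate
12 | 3-chloro-2-hydroxy-4-methoxy-6-propylbenzoic trifluoroacetic anhydride (not isolated) | CCCc1cc(OC)c(Cl)c(O)c1C(=O)OC(=O)C(F)(F)F | intermediate
13 | benzyl 4-[(3-chloro-2-hydroxy-4-methoxy-6-propylbenzoyl)oxy]-2-hydroxy-6-pentylbenzoate | CCCCCc1cc(OC(=O)c2c(CCC)cc(OC)c(Cl)c2O)cc(O)c1C(=O)OCc1ccccc1 | intermediate
14 | 4-[(3-chloro-2-hydroxy-4-methoxy-6-propylbenzoyl)oxy]-2-hydroxy-6-pentylbenzoic acid | CCCCCc1cc(OC(=O)c2c(CCC)cc(OC)c(Cl)c2O)cc(O)c1C(=O)O | target

## Step count and risks

Total step count: 8. Longest linear sequence: 6 steps (steps 1, 2, 4, 5, 7 and 8, from **1** to **14**). Steps 3 and 6 are single-step branches.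

**Step 4 (key step).** The chlorine-bearing diene terminus is less nucleophilic and more hindered than that of the parent diene. Desilylation of **3** by the Lewis acid, or chloride-induced demethylation and oligomerization of **6**, may therefore outrun the conjugate addition. First attack at the ketone carbon would give the ring with methoxy and propyl exchanged. The fallback sets out from **6** and returns at **9**, giving up the built-in placement of chlorine. Compound **6** is combined under the same TiCl4 conditions with commercial 1-methoxy-1,3-bis(trimethylsilyloxy)buta-1,3-diene (C=C(O[Si](C)(C)C)C=C(OC)O[Si](C)(C)C), whose terminus is unhindered, to give methyl 2-hydroxy-4-methoxy-6-propylbenzoate F1. Chlorination with SO2Cl2 (1 equiv, CH2Cl2, 0 °C) then gives methyl 3-chloro-2-hydroxy-4-methoxy-6-propylbenzoate F2, which must be separated from its 5-chloro isomer. Saponification as in step 5 gives **9**.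

**Step 3.** Chloride may dealkylate the dimethoxycarbenium intermediate to a β-keto ester instead of letting it lose a proton. A second acylation or hydrolysis of the acid-labile ketene acetal on isolation is also possible. The fallback sets out from **4** and returns at **6**. Friedel–Crafts acylation of 1,1-dichloroethene with **4** (AlCl3, CH2Cl2, 0 °C) gives 1,1,1-trichlorohexan-3-one F3. This loses HCl on distillation to give 1,1-dichlorohex-1-en-3-one F4. Two addition–elimination steps with NaOMe (2 equiv, MeOH, 0 °C) replace both vinylic chlorines and give **6**.

**Step 5.** Saponification may stall, because the ester is di-ortho-substituted and the phenoxide deactivates the carbonyl group. Forcing the conditions or acidifying warm would lead to decarboxylation. The fallback avoids hydrolysis altogether; it sets out from **6** and returns at **9**. Commercial tert-butyl 4-chloro-3-oxobutanoate (CC(C)(C)OC(=O)CC(=O)CCl) is silylated as in step 1 to tert-butyl (2Z)-4-chloro-3-(trimethylsilyloxy)but-2-enoate F5. A second silylation as in step 2 gives (1Z,3Z)-1-tert-butoxy-4-chloro-1,3-bis(trimethylsilyloxy)buta-1,3-diene F6. Union with **6** as in step 4 gives tert-butyl 3-chloro-2-hydroxy-4-methoxy-6-propylbenzoate F7. Brief treatment with CF3CO2H in CH2Cl2 at 0–20 °C then releases **9**; any ester already cleaved by TiCl4 converges on the same acid.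

**Step 7.** The activated acid may esterify itself through its own O2' hydroxyl. The acylium ion may C-acylate the electron-rich ring A, or O2 may be acylated as well as O4. The fallback protects O2' and uses base-mediated acylation; it sets out from **8** and returns at **14**. Benzylation (BnBr, K2CO3, DMF) gives ethyl 2-(benzyloxy)-3-chloro-4-methoxy-6-propylbenzoate F8. Saponification (KOH, aqueous DMSO) gives 2-(benzyloxy)-3-chloro-4-methoxy-6-propylbenzoic acid F9. Oxalyl chloride with catalytic DMF gives 2-(benzyloxy)-3-chloro-4-methoxy-6-propylbenzoyl chloride F10. Reaction with **11** (pyridine, catalytic DMAP, CH2Cl2) gives benzyl 4-{[2-(benzyloxy)-3-chloro-4-methoxy-6-propylbenzoyl]oxy}-2-hydroxy-6-pentylbenzoate F11. Hydrogenolysis over Pd/C removes both benzyl groups and gives **14**.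

**Step 8.** Reductive loss of chlorine at C3' may compete with benzyl cleavage. The fallback removes the ring A ester without hydrogen; it sets out from **10** and returns at **14**. Alkylation with allyl bromide (KHCO3, DMF) gives prop-2-en-1-yl 2,4-dihydroxy-6-pentylbenzoate F12. Coupling with **9** as in step 7 gives prop-2-en-1-yl 4-[(3-chloro-2-hydroxy-4-methoxy-6-propylbenzoyl)oxy]-2-hydroxy-6-pentylbenzoate F13. Deallylation with catalytic Pd(PPh3)4 and PhSiH3 in CH2Cl2 at 20 °C gives **14**. Zerovalent palladium with triarylphosphine ligands should not insert into the electron-rich aryl chloride at this temperature, and no nucleophilic amine is present to attack the depside ester.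

## Further compounds

F1 | step 4 | methyl 2-hydroxy-4-methoxy-6-propylbenzoate | CCCc1cc(OC)cc(O)c1C(=O)OC
F2 | step 4 | methyl 3-chloro-2-hydroxy-4-methoxy-6-propylbenzoate | CCCc1cc(OC)c(Cl)c(O)c1C(=O)OC
F3 | step 3 | 1,1,1-trichlorohexan-3-one | CCCC(=O)CC(Cl)(Cl)Cl
F4 | step 3 | 1,1-dichlorohex-1-en-3-one | CCCC(=O)C=C(Cl)Cl
F5 | step 5 | tert-butyl (2Z)-4-chloro-3-(trimethylsilyloxy)but-2-enoate | CC(C)(C)OC(=O)/C=C(\O[Si](C)(C)C)CCl
F6 | step 5 | (1Z,3Z)-1-tert-butoxy-4-chloro-1,3-bis(trimethylsilyloxy)buta-1,3-diene | Cl/C=C(\O[Si](C)(C)C)/C=C(/OC(C)(C)C)O[Si](C)(C)C
F7 | step 5 | tert-butyl 3-chloro-2-hydroxy-4-methoxy-6-propylbenzoate | CCCc1cc(OC)c(Cl)c(O)c1C(=O)OC(C)(C)C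
F8 | step 7 | ethyl 2-(benzyloxy)-3-chloro-4-methoxy-6-propylbenzoate | CCCc1cc(OC)c(Cl)c(OCc2ccccc2)c1C(=O)OCC
F9 | step 7 | 2-(benzyloxy)-3-chloro-4-methoxy-6-propylbenzoic acid | CCCc1cc(OC)c(Cl)c(OCc2ccccc2)c1C(=O)O
F10 | step 7 | 2-(benzyloxy)-3-chloro-4-methoxy-6-propylbenzoyl chloride | CCCc1cc(OC)c(Cl)c(OCc2ccccc2)c1C(=O)Cl
F11 | step 7 | benzyl 4-{[2-(benzyloxy)-3-chloro-4-methoxy-6-propylbenzoyl]oxy}-2-hydroxy-6-pentylbenzoate | CCCCCc1cc(OC(=O)c2c(CCC)cc(OC)c(Cl)c2OCc2ccccc2)cc(O)c1C(=O)OCc1ccccc1
F12 | step 8 | prop-2-en-1-yl 2,4-dihydroxy-6-pentylbenzoate | CCCCCc1cc(O)cc(O)c1C(=O)OCC=C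
F13 | step 8 | prop-2-en-1-yl 4-[(3-chloro-2-hydroxy-4-methoxy-6-propylbenzoyl)oxy]-2-hydroxy-6-pentylbenzoate | CCCCCc1cc(OC(=O)c2c(CCC)cc(OC)c(Cl)c2O)cc(O)c1C(=O)OCC=C
A1 | alternative 1 | dibenzyl malonate | O=C(CC(=O)OCc1ccccc1)OCc1ccccc1
A2 | alternative 1 | (E)-non-3-en-2-one | CCCCC/C=C/C(C)=O
A3 | alternative 1 | benzyl 2,4-dioxo-6-pentylcyclohexane-1-carboxylate (racemic trans, one enantiomer drawn) | CCCCC[C@@H]1CC(=O)CC(=O)[C@H]1C(=O)OCc1ccccc1
A4 | alternative 2 | 3-(benzyloxy)-2-chloro-4-iodo-1-methoxy-5-propylbenzene | CCCc1cc(OC)c(Cl)c(OCc2ccccc2)c1I
A5 | alternative 2 | carbon monoxide | [C-]#[O+]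
A6 | alternative 2 | benzyl 4-{[2-(benzyloxy)-3-chloro-4-methoxy-6-propylbenzoyl]oxy}-2-hydroxy-6-pentylbenzoate | CCCCCc1cc(OC(=O)c2c(CCC)cc(OC)c(Cl)c2OCc2ccccc2)cc(O)c1C(=O)OCc1ccccc1
A7 | alternative 3 | benzyl 4-(hex-2-ynoyloxy)-2-hydroxy-6-pentylbenzoate | CCCC#CC(=O)Oc1cc(O)c(C(=O)OCc2ccccc2)c(CCCCC)c1
A8 | alternative 3 | 2-chloro-1,3-dimethoxy-1-(trimethylsilyloxy)buta-1,3-diene (geometry not defined) | C=C(OC)C(Cl)=C(OC)O[Si](C)(C)C
A9 | alternative 3 | benzyl 4-[(3-chloro-2-hydroxy-4-methoxy-6-propylbenzoyl)oxy]-2-hydroxy-6-pentylbenzoate | CCCCCc1cc(OC(=O)c2c(CCC)cc(OC)c(Cl)c2O)cc(O)c1C(=O)OCc1ccccc1
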